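**Plan**

- Retrosynthesis: the three B-ring phenols are masked as MOM ethers. Ring C (O1, C2, C3, C4, C4a, C8a) is then cut at C4–C4a and O1–C2, giving 2,4-diprenylphloroglucinol (ring A with both of its prenyl groups) and an α-prenyl aroylacetate (C2, C3, C4, the 3-prenyl group and ring B).
- Enabling feature: in ring A, C6 and C8 carry prenyl groups and C5, C7 and C8a carry oxygen. C4a is therefore the only free ring carbon and lies between two oxygens that are interchangeable in the mirror-symmetric triol, so only one chromone can form.
- Forward: phloroglucinol is C-diprenylated. 2',4',5'-Trihydroxyacetophenone is MOM-protected, C-ethoxycarbonylated and α-prenylated. Ring C closes last in a thermal pyranone annulation of the two halves, and methanolic acid then frees ring B.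
- Stereochemistry: the target has no stereocentre and no stereogenic double bond, so nothing has to be set or preserved.

Key step: step 5

Remark: every olefin carries two methyl groups on one carbon and there is no sp3 stereocentre, so the compound is achiral; "single enantiomer" is read as the one constitution drawn.

**Route**

Step 1
Reactants: 1 phloroglucinol; 2 prenyl bromide
Product: 3 2,4-diprenylphloroglucinol
Conditions: 2 (2.1 equiv), 10% aq. KOH, 0 °C → rt, Ar; then 1 M HCl to pH 5; chromatography
Reagents that add atoms: none
Why: Alkylation of the ambident phloroglucinolate with an allylic bromide in water goes mainly at carbon (C-prenylation of a polyphenolate), and with about two equivalents the 2,4-dialkylated triol should be separable from mono- and tri-alkylated material.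

Step 2
Reactants: 4 2',4',5'-trihydroxyacetophenone
Product: 5 2',4',5'-tris(methoxymethoxy)acetophenone
Conditions: NaH (3.3 equiv), MOMCl (3.6 equiv), DMF, 0 °C → rt, Ar
Reagents that add atoms: chloromethyl methyl ether (MOMCl), COCCl
Why: Williamson-type O-alkylation of the three sodium phenoxides; full deprotonation by NaH also frees the ketone-chelated 2'-hydroxyl, so all three oxygens should be capped.

Step 3
Reactants: 5 2',4',5'-tris(methoxymethoxy)acetophenone; 6 diethyl carbonate
Product: 7 ethyl 3-oxo-3-[2,4,5-tris(methoxymethoxy)phenyl]propanoate
Conditions: NaH (2.5 equiv), 6 (5 equiv), THF, reflux (ketone added slowly); AcOH, 0 °C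
Reagents that add atoms: none
Why: Crossed Claisen condensation of the methyl ketone enolate with diethyl carbonate, pulled to completion by deprotonation of the β-keto ester as it forms; the MOM acetals are inert to base and should survive the cold acetic acid quench.

Step 4
Reactants: 7 ethyl 3-oxo-3-[2,4,5-tris(methoxymethoxy)phenyl]propanoate; 2 prenyl bromide
Product: 8 ethyl 2-prenyl-3-oxo-3-[2,4,5-tris(methoxymethoxy)phenyl]propanoate
Conditions: 2 (1.05 equiv), K2CO3 (1.5 equiv), acetone, rt → 50 °C
Reagents that add atoms: none
Why: SN2 C-alkylation of the doubly stabilised β-keto ester enolate by the allylic bromide, held at mono-prenylation by one equivalent of electrophile and the weak carbonate base; the new α-stereocentre forms racemic and is of no consequence because it becomes sp2 C3 in step 5.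

Step 5
Reactants: 3 2,4-diprenylphloroglucinol; 8 ethyl 2-prenyl-3-oxo-3-[2,4,5-tris(methoxymethoxy)phenyl]propanoate
Product: 11 5,7-dihydroxy-3,6,8-triprenyl-2-[2,4,5-tris(methoxymethoxy)phenyl]chromen-4-one, via aroylketene 9 (not isolated), via triketone 10 (not isolated)
Conditions: 8 (1.4 equiv), neat melt, Ar stream, microwave, ramp to 220–240 °C, hold ≤10 min (EtOH and H2O swept out)
Reagents that add atoms: none
Why: On heating, the enol of 8 expels ethanol to give aroylketene 9, whose ketene carbon is attacked by C6 of triol 3, the only unsubstituted ring carbon, to give triketone 10 after tautomerisation; any aryl ester formed by O-attack returns to 9 at this temperature, so material drains to the C-acyl product. A hydroxyl ortho to the new acyl group then adds to the aryl ketone and water is lost, which closes ring C as the 4-pyranone by 6-exo-trig addition followed by dehydration and completes the C4–C4a and O1–C2 bonds. The closest known reaction is the Mentzer (uncatalysed thermal Simonis-type) chromone synthesis from phloroglucinols and α-substituted aroylacetates. No stereocentre is created, and the racemic α-carbon of 8 becomes sp2 C3. The step needs chromone rather than coumarin formation and a single direction of ring closure: the neutral melt offers no acid to activate the hindered, electron-rich aryl ketone towards attack by the ring carbon, so acylation runs through the ester-derived ketene carbon, and the mirror symmetry of 3 makes the two hydroxyls flanking the acylated carbon equivalent, so either closure gives the same flavone. Short heating under argon is chosen to spare the ortho-prenyl phenols and the MOM acetals.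

Step 6
Reactants: 11 5,7-dihydroxy-3,6,8-triprenyl-2-[2,4,5-tris(methoxymethoxy)phenyl]chromen-4-one
Product: 12 5,7-dihydroxy-3,6,8-triprenyl-2-(2,4,5-trihydroxyphenyl)chromen-4-one
Conditions: HCl (1.25 M in MeOH)/THF, degassed, Ar, 0 °C → rt
Reagents that add atoms: none
Why: Acid-catalysed transacetalisation of the three aryl MOM ethers to dimethoxymethane in methanol, the usual unmasking of prenylated polyphenols; at or below room temperature acetal cleavage should outpace protonation of the trisubstituted olefins.

**Compound list**

1 | phloroglucinol (benzene-1,3,5-triol) | Oc1cc(O)cc(O)c1 | starting material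
2 | prenyl bromide (1-bromo-3-methylbut-2-ene) | CC(C)=CCBr | starting material
3 | 2,4-diprenylphloroglucinol [2,4-bis(3-methylbut-2-en-1-yl)benzene-1,3,5-triol] | Oc1cc(O)c(CC=C(C)C)c(O)c1CC=C(C)C | intermediate
4 | 2',4',5'-trihydroxyacetophenone | CC(=O)c1cc(O)c(O)cc1O | starting material
5 | 2',4',5'-tris(methoxymethoxy)acetophenone | CC(=O)c1cc(OCOC)c(OCOC)cc1OCOC | intermediate
6 | diethyl carbonate | CCOC(=O)OCC | starting material
7 | ethyl 3-oxo-3-[2,4,5-tris(methoxymethoxy)phenyl]propanoate | CCOC(=O)CC(=O)c1cc(OCOC)c(OCOC)cc1OCOC | intermediate
8 | ethyl 2-prenyl-3-oxo-3-[2,4,5-tris(methoxymethoxy)phenyl]propanoate (racemic at the α-carbon) | CCOC(=O)C(CC=C(C)C)C(=O)c1cc(OCOC)c(OCOC)cc1OCOC | intermediate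
9 | aroylketene, 5-methyl-2-[2,4,5-tris(methoxymethoxy)benzoyl]hexa-1,4-dien-1-one (formed in the flask in step 5, not isolated) | O=C=C(CC=C(C)C)C(=O)c1cc(OCOC)c(OCOC)cc1OCOC | intermediate
10 | triketone, 2-prenyl-1-(2,4,6-trihydroxy-3,5-diprenylphenyl)-3-[2,4,5-tris(methoxymethoxy)phenyl]propane-1,3-dione (racemic, enolisable; formed in the flask in step 5, not isolated) | CC(C)=CCc1c(O)c(CC=C(C)C)c(O)c(C(=O)C(CC=C(C)C)C(=O)c2cc(OCOC)c(OCOC)cc2OCOC)c1O | intermediate
11 | 5,7-dihydroxy-3,6,8-triprenyl-2-[2,4,5-tris(methoxymethoxy)phenyl]chromen-4-one | CC(C)=CCc1c(O)c(CC=C(C)C)c2oc(-c3cc(OCOC)c(OCOC)cc3OCOC)c(CC=C(C)C)c(=O)c2c1O | intermediate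
12 | 5,7-dihydroxy-3,6,8-tris(3-methylbut-2-en-1-yl)-2-(2,4,5-trihydroxyphenyl)-4H-chromen-4-one (achiral) | CC(C)=CCc1c(O)c(CC=C(C)C)c2oc(-c3cc(O)c(O)cc3O)c(CC=C(C)C)c(=O)c2c1O | target

**Step count and risks**

Total steps: 6. Longest linear sequence: 5 steps (4 → 5 → 7 → 8 → 11 → 12); the ring-A branch (1 → 3) joins at step 5.

Steps most likely to fail:

Step 5. The prenylated triol may break down in the melt before C-acylation is complete: prenyl side chains can close onto neighbouring hydroxyls, the electron-rich ring can decompose oxidatively, and 8 can be lost by hydrolysis and decarboxylation with the water released. The fallback sets out from 1 and 8 and moves the A-ring prenylation behind the annulation. The same thermal condensation run on phloroglucinol itself, which carries no heat-sensitive side chain, should give 5,7-dihydroxy-3-prenyl-2-[2,4,5-tris(methoxymethoxy)phenyl]chromen-4-one F1. Double C-prenylation of F1 with 2 (NaOMe, MeOH, rt) at C6 and C8, the only nucleophilic carbons left on the phenoxide ring, returns to the route at 11.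

Step 1. Over-alkylation of the very nucleophilic phenolate (geminal C-diprenylation with loss of aromaticity, triprenylation) and O-alkylation may leave the 2,4-isomer as a minor part of a statistical mixture. The fallback sets out from 1 and places each prenyl group by directed metalation.
- Exhaustive O-protection (NaH, MOMCl, DMF) should give 1,3,5-tris(methoxymethoxy)benzene F2.
- n-BuLi (THF, 0 °C) removes the proton between two MOM ethers to give 2-lithio-1,3,5-tris(methoxymethoxy)benzene F3, which with CuI (cat.) and 2 gives 2-prenyl-1,3,5-tris(methoxymethoxy)benzene F4.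
- A second lithiation, again between two MOM ethers, gives 4-lithio-2-prenyl-1,3,5-tris(methoxymethoxy)benzene F5, and coupling with 2 gives 2,4-diprenyl-1,3,5-tris(methoxymethoxy)benzene F6.
- Brief treatment with methanolic HCl at 0 °C removes the acetals and returns to the route at 3.

Step 6. Protonation of the prenyl olefins may compete with acetal cleavage, so that the 5- or 7-hydroxyl (or methanol) adds to the tertiary cation and a chroman forms; the hydroxyquinol ring B may also oxidise in air. The fallback sets out from 11 and replaces protic solvolysis by a base-buffered silyl exchange. TMSOTf and 2,2'-bipyridyl (CH2Cl2, 0 °C) should convert the aryl MOM ethers into aryl silyl ethers and silylate the free phenols, giving 5,7-bis(trimethylsilyloxy)-3,6,8-triprenyl-2-[2,4,5-tris(trimethylsilyloxy)phenyl]chromen-4-one F7. Addition of degassed water at rt hydrolyses the silyl ethers under near-neutral conditions and returns to the route at 12.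

**Further compounds**

F1 | step 5 | 5,7-dihydroxy-3-prenyl-2-[2,4,5-tris(methoxymethoxy)phenyl]chromen-4-one | CC(C)=CCc1c(-c2cc(OCOC)c(OCOC)cc2OCOC)oc2cc(O)cc(O)c2c1=O
F2 | step 1 | 1,3,5-tris(methoxymethoxy)benzene | COCOc1cc(OCOC)cc(OCOC)c1
F3 | step 1 | 2-lithio-1,3,5-tris(methoxymethoxy)benzene | [Li]c1c(OCOC)cc(OCOC)cc1OCOC
F4 | step 1 | 2-prenyl-1,3,5-tris(methoxymethoxy)benzene | COCOc1cc(OCOC)c(CC=C(C)C)c(OCOC)c1
F5 | step 1 | 4-lithio-2-prenyl-1,3,5-tris(methoxymethoxy)benzene | [Li]c1c(OCOC)cc(OCOC)c(CC=C(C)C)c1OCOC
F6 | step 1 | 2,4-diprenyl-1,3,5-tris(methoxymethoxy)benzene | COCOc1cc(OCOC)c(CC=C(C)C)c(OCOC)c1CC=C(C)C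
F7 | step 6 | 5,7-bis(trimethylsilyloxy)-3,6,8-triprenyl-2-[2,4,5-tris(trimethylsilyloxy)phenyl]chromen-4-one | CC(C)=CCc1c(O[Si](C)(C)C)c(CC=C(C)C)c2oc(-c3cc(O[Si](C)(C)C)c(O[Si](C)(C)C)cc3O[Si](C)(C)C)c(CC=C(C)C)c(=O)c2c1O[Si](C)(C)C
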